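Late in the earlier runs target fell slowly, so I began at the last south reading, 79 % at 2.50 d.

| flask | starting material | capture agent | remark | time |
|---|---|---|---|---|
| south | 1 M | 0.067 M | run made earlier |  |
| north-west | 1 M | 0.15 M | run made earlier |  |
| south-east | 1.5 M | 0.10 M | run made earlier |  |
| flask | 1.0 M | 0.100 M |  | 3.0 d |

- south (time / d: target / %): 0.0556: 52; 0.104: 78; 0.208: 86; 0.417: 86; 0.625: 86; 1.25: 81; 2.50: 79
- north-west (time / d: target / %): 0.0556: 51; 0.104: 76; 0.208: 86; 0.417: 84; 0.625: 82; 1.25: 79; 2.50: 75
- south-east (time / d: target / %): 0.0556: 53; 0.167: 89; 0.417: 89; 1.04: 85; 2.50: 82

(readings scatter by 2 percentage points)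

- time, not beyond 3.0 d, at which the flask holds most target
- the amount of target, in percent of the starting material charged, at that time

I supposed a stoichiometric loss: capture agent withdraws its own fraction of the charge, 6.70 % in the south run. Dividing the reading by what remained gave 84.7 %, which I called the keep share, target as a part of the charge not withdrawn late in a run. For the flask, whose capture agent is 10.0 % of the charge, this gave 76.2 % at the end, less than the 86 % read at 0.208 d in the south run. So I put the maximum early. The south and north-west runs bracket the flask in capture agent and both read 86 % at that time, so I committed to about that amount near that time.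

The weak link was the one-for-one loss. The north-west run, with more capture agent than the others, gave a keep share of 88.2 % against 84.7 %, with a scatter of 2 percentage points on each reading, so I kept the link, loosely.

The forecast gave 0.3 d and 86.5 %, later than my time, and warned: “The peak is flat, so its time is poorly fixed”.

The flask gave 0.240 d and 86.2 %, with 0.00557 % of the starting material left then.

    starting material → open intermediate (k = 1.70 h⁻¹)
    open intermediate ⇌ target (K = 15.0, k = 1.10 h⁻¹)
    open intermediate ⇌ isomer of the product (K = 36.0, k = 0.0230 h⁻¹)
    open intermediate + capture agent → trapped intermediate (k = 0.800 M⁻¹ h⁻¹)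

At 3.00 d the flask held 75.3 % target against the keep-share reckoning of 76.2 %. For the neighbour, charged with 0.40 M of capture agent and otherwise like the flask, the same reckoning gave 50.8 % target. At 3.00 d it held 37.2 % trapped intermediate and 52.0 % target.

(All runs are simulated with constants of no real substance; the scatter is artificial.)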